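The route cuts the only C=C bond of the cyclohexene, C4=C5, which lies between carbinol C3 and chloride-bearing C6 (C1 = quaternary carbinol carrying C7H2OBz, C2 = CHOBz, C3 = CHOH, C6 = CHCl). The key step is a ring-closing metathesis of an acyclic octa-1,3,7-triene. Its central (Z)-trisubstituted C1=C6 alkene, inherited from a furan ring, holds the two vinyl termini together. One operation therefore builds the whole carbocycle as a trans-dioxygenated cyclohexa-1,3-diene. C2 and C3 are set beforehand by one reagent-controlled alkoxyallylboration. Afterwards the surviving C1=C6 alkene is epoxidised under direction of the C2 hydroxyl. Chloride then opens the vinyl oxirane at allylic C6 with inversion and gives the trans-chlorohydrin.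

Key step: step 5

Assumption: 3-(methoxymethoxy)prop-1-ene (5) and (+)-Ipc2BOMe are taken as catalogue chemicals, and dimethyldioxirane is used as a freshly prepared, dried acetone solution.

Step 1
Reactants: 1 furan-3-ylmethanol
Product: 2 furan-3-ylmethyl benzoate
Conditions: BzCl, Et3N, DMAP (cat.), CH2Cl2, 0 °C to rt
Reagents that add atoms: benzoyl chloride, O=C(Cl)c1ccccc1
Why: DMAP-catalysed O-acylation (esterification) of the unhindered primary alcohol installs the C7 benzoate of the target at the start and masks the hydroxyl that would otherwise trap the dialdehyde of step 2 as a hemiacetal; no stereocentre is formed.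

Step 2
Reactants: 2 furan-3-ylmethyl benzoate
Product: 3 (2Z)-2-[(benzoyloxy)methyl]but-2-enedial
Conditions: dimethyldioxirane (dry acetone solution, 1.05 equiv), −78 to 0 °C; concentrated cold and used at once
Reagents that add atoms: dimethyldioxirane, CC1(C)OO1
Why: Oxidative ring opening of a furan to a cis-enedial by oxygen-atom transfer carries the ring geometry into the (Z)-C1=C6 alkene, so that the future C2 and C5 stand cis, and the neutral medium with acetone as sole by-product avoids acid- or base-induced Z-to-E isomerisation.

Step 3
Reactants: 3 (2Z)-2-[(benzoyloxy)methyl]but-2-enedial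
Product: 4 (2Z)-2-[(benzoyloxy)methyl]penta-2,4-dienal
Conditions: Ph3PCH3Br, KN(SiMe3)2, THF, 0 °C; ylide (1.0 equiv) added slowly to 3, THF, −78 °C
Reagents that add atoms: methyltriphenylphosphonium bromide, C[P+](c1ccccc1)(c1ccccc1)c1ccccc1.[Br-]
Why: In this Wittig methylenation under kinetic control the non-stabilised ylide adds 1,2 to the formyl group on the unbranched alkene carbon C6 faster than to the formyl group flanked by the C1 branch, one equivalent at low temperature stops at mono-olefination, and the alkene geometry is not touched.

Step 4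
Reactants: 4 (2Z)-2-[(benzoyloxy)methyl]penta-2,4-dienal; 5 3-(methoxymethoxy)prop-1-ene
Product: 8 (2Z)-2-[(1S,2S)-1-hydroxy-2-(methoxymethoxy)but-3-en-1-yl]penta-2,4-dien-1-yl benzoate, via Z-alkoxyallylborane 6 (not isolated), via borinate adduct 7 (not isolated)
Conditions: 5, s-BuLi, THF, −78 °C; (+)-Ipc2BOMe; BF3·OEt2; then 4, −78 °C; 30% H2O2, pH 7 buffer, MeOH, 0 °C
Reagents that add atoms: none
Why: In this Brown asymmetric alkoxyallylboration the closed chair (Zimmerman–Traxler) transition state converts the Z geometry of 6 into the syn C2/C3 relationship, the isopinocampheyl groups derived from (−)-α-pinene direct the allyl unit to the Re face of the achiral aldehyde and so fix both centres absolutely, and the product carries C2–OH free and C3–O masked, which differentiates the two oxygens.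

Step 5
Reactants: 8 (2Z)-2-[(1S,2S)-1-hydroxy-2-(methoxymethoxy)but-3-en-1-yl]penta-2,4-dien-1-yl benzoate
Product: 9 [(5S,6S)-6-hydroxy-5-(methoxymethoxy)cyclohexa-1,3-dien-1-yl]methyl benzoate
Conditions: second-generation Hoveyda–Grubbs catalyst (5 mol %), 1,4-benzoquinone (10 mol %), CH2Cl2 (2 mM), 40 °C
Reagents that add atoms: none
Why: Chauvin mechanism: the ruthenium alkylidene exchanges with one monosubstituted vinyl group, undergoes intramolecular [2+2] cycloaddition with the other, and cycloreversion creates C4=C5 and expels ethene. The closest known reaction type is diene–ene ring-closing metathesis of octa-1,3,7-trienes to cyclohexa-1,3-dienes. The single ring formed is the six-membered carbocycle, closed by joining the two terminal sp2 carbons C4 and C5, and its size allows only the cis alkene. No stereocentre is created, and C2 and C3 are not touched. The step needs site selectivity among three alkenes and cyclisation in preference to oligomerisation: the trisubstituted C1=C6 alkene, deactivated by two allylic oxygens, is inert and its engagement would demand a cyclobutene, whereas its Z geometry places C5 next to the C2–C3–C4 arm, so that closure should be fast at high dilution. Neutral conditions, moderate temperature and 1,4-benzoquinone as hydride scavenger guard against alkene migration and against aromatisation of the diene by loss of water or of the acetal.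

Step 6
Reactants: 9 [(5S,6S)-6-hydroxy-5-(methoxymethoxy)cyclohexa-1,3-dien-1-yl]methyl benzoate
Product: 10 [(1R,2R,3S,6S)-2-hydroxy-3-(methoxymethoxy)-7-oxabicyclo[4.1.0]hept-4-en-1-yl]methyl benzoate (oxirane oxygen cis to the C2 hydroxyl, trans to the C3 acetal)
Conditions: VO(acac)2 (5 mol %), t-BuOOH (decane solution, 1.2 equiv), CH2Cl2, 0 °C
Reagents that add atoms: tert-butyl hydroperoxide, CC(C)(C)OO
Why: In this hydroxyl-directed epoxidation of a cyclic allylic alcohol (VO(acac)2/t-BuOOH) the vanadium alkoxide of the pseudoaxial C2 hydroxyl delivers oxygen to the adjacent C1=C6 alkene on its own face, which sets C1 and C6 with the oxirane cis to C2–O, while the merely homoallylic C4=C5 alkene is left alone.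

Step 7
Reactants: 10 [(1R,2R,3S,6S)-2-hydroxy-3-(methoxymethoxy)-7-oxabicyclo[4.1.0]hept-4-en-1-yl]methyl benzoate
Product: 11 [(1S,2R,3S,6S)-2-(benzoyloxy)-3-(methoxymethoxy)-7-oxabicyclo[4.1.0]hept-4-en-1-yl]methyl benzoate
Conditions: Bz2O, Et3N, DMAP, CH2Cl2, 0 °C to rt
Reagents that add atoms: benzoic anhydride, O=C(OC(=O)c1ccccc1)c1ccccc1
Why: DMAP-catalysed esterification with the chloride-free anhydride acylates the only free hydroxyl without opening the vinyl oxirane, and any earlier O7-to-O2 benzoyl shift is harmless because both oxygens end up benzoylated; no stereocentre is affected (the C1 descriptor changes only through ligand ranking).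

Step 8
Reactants: 11 [(1S,2R,3S,6S)-2-(benzoyloxy)-3-(methoxymethoxy)-7-oxabicyclo[4.1.0]hept-4-en-1-yl]methyl benzoate
Product: 13 [(1R,2R,5S,6R)-6-(benzoyloxy)-2-chloro-1,5-dihydroxycyclohex-3-en-1-yl]methyl benzoate, via MOM-protected chlorohydrin 12 (not isolated)
Conditions: HCl (4 M in 1,4-dioxane, 5 equiv), CH2Cl2, −20 to 0 °C; then H2O (10 equiv), rt
Reagents that add atoms: hydrogen chloride, Cl
Why: In this acid-promoted SN2-type opening of a vinyl oxirane followed by acetal hydrolysis, the protonated oxirane is cleaved at the allylic C6–O bond (C1 is deactivated by its two acyloxy-bearing neighbours), chloride enters anti and inverts C6 to give the trans-chlorohydrin with C1 retained, and the same acid with added water then removes the methoxymethyl group from O3.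

Compound list
1 | furan-3-ylmethanol | OCc1ccoc1 | starting material
2 | furan-3-ylmethyl benzoate | O=C(OCc1ccoc1)c1ccccc1 | intermediate
3 | (2Z)-2-[(benzoyloxy)methyl]but-2-enedial | O=C/C=C(\C=O)COC(=O)c1ccccc1 | intermediate
4 | (2Z)-2-[(benzoyloxy)methyl]penta-2,4-dienal | C=C/C=C(\C=O)COC(=O)c1ccccc1 | intermediate
5 | 3-(methoxymethoxy)prop-1-ene (allyl methoxymethyl ether) | C=CCOCOC | starting material
6 | [(2Z)-3-(methoxymethoxy)prop-2-en-1-yl]diisopinocampheylborane, Ipc groups from (−)-α-pinene | COCO/C=C\CB([C@H]1C[C@H]2C[C@@H]([C@@H]1C)C2(C)C)[C@H]1C[C@H]2C[C@@H]([C@@H]1C)C2(C)C | intermediate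
7 | diisopinocampheylborinate ester of 8 (boron on the C2 oxygen) | C=C/C=C(\[C@H](OB([C@H]1C[C@H]2C[C@@H]([C@@H]1C)C2(C)C)[C@H]1C[C@H]2C[C@@H]([C@@H]1C)C2(C)C)[C@@H](OCOC)C=C)COC(=O)c1ccccc1 | intermediate
8 | (2Z)-2-[(1S,2S)-1-hydroxy-2-(methoxymethoxy)but-3-en-1-yl]penta-2,4-dien-1-yl benzoate | C=C/C=C(\[C@H](O)[C@@H](OCOC)C=C)COC(=O)c1ccccc1 | intermediate
9 | [(5S,6S)-6-hydroxy-5-(methoxymethoxy)cyclohexa-1,3-dien-1-yl]methyl benzoate | O=C(OCC1=CC=C[C@H](OCOC)[C@H]1O)c1ccccc1 | intermediate
10 | [(1R,2R,3S,6S)-2-hydroxy-3-(methoxymethoxy)-7-oxabicyclo[4.1.0]hept-4-en-1-yl]methyl benzoate | O=C(OC[C@]12O[C@H]1C=C[C@H](OCOC)[C@H]2O)c1ccccc1 | intermediate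
11 | [(1S,2R,3S,6S)-2-(benzoyloxy)-3-(methoxymethoxy)-7-oxabicyclo[4.1.0]hept-4-en-1-yl]methyl benzoate | O=C(OC[C@]12O[C@H]1C=C[C@H](OCOC)[C@H]2OC(=O)c1ccccc1)c1ccccc1 | intermediate
12 | [(1R,2R,5S,6R)-6-(benzoyloxy)-2-chloro-1-hydroxy-5-(methoxymethoxy)cyclohex-3-en-1-yl]methyl benzoate | O=C(OC[C@]1(O)[C@H](Cl)C=C[C@H](OCOC)[C@H]1OC(=O)c1ccccc1)c1ccccc1 | intermediate
13 | [(1R,2R,5S,6R)-6-(benzoyloxy)-2-chloro-1,5-dihydroxycyclohex-3-en-1-yl]methyl benzoate | O=C(OC[C@]1(O)[C@H](Cl)C=C[C@H](O)[C@H]1OC(=O)c1ccccc1)c1ccccc1 | target

Total step count: 8. Longest linear sequence: 8 (1 to 13).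

Steps most likely to fail

1. Step 5 (ring-closing metathesis).
   - What may go wrong: loading of the catalyst on the diene terminus gives a stabilised vinylalkylidene that turns over slowly. Intermolecular metathesis competes. The cyclohexadiene may also aromatise by loss of water or of the acetal during a long reaction.
   - Fallback (sets out from 8, comes back at 11): the conjugated diene is removed before the ring is closed. Benzoylation of 8 (Bz2O, DMAP, Et3N) gives the dibenzoate triene F1. Shi epoxidation with the L-sorbose-derived enantiomer of the fructose ketone (KHSO5, K2CO3 buffer, MeCN/dimethoxymethane, 0 °C) should take the only trisubstituted alkene on the required face and give the cis-vinyl oxirane F2. Ring-closing metathesis of F2 (second-generation Grubbs catalyst, CH2Cl2, 40 °C) then forms the same C4=C5 bond between two isolated vinyl groups that the oxirane holds cis, and leads directly to 11.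

2. Step 3 (mono-methylenation of the dialdehyde).
   - What may go wrong: discrimination between the two formyl groups may be poor. Double olefination and base-induced Z-to-E isomerisation of the enedial are also possible.
   - Fallback (sets out from 3, comes back at 9): the methylene group is never installed. The base-free stabilised ylide Ph3P=CHCO2Me is added to the cold acetone solution of 3. It should react only at the unhindered formyl group and give the formyl dienoate F3. The alkoxyallylboration of step 4 applied to F3 gives the trienoate alcohol F4. Ring-closing metathesis of F4 starts at the C4 vinyl group, closes onto the C5 carbon of the enoate and expels methyl acrylate instead of ethene to give 9.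

3. Step 8 (oxirane opening and acetal cleavage in one flask).
   - What may go wrong: chloride attack at C6 competes with participation of the C7 benzoate carbonyl and with SN2' attack at C4. Slow acetal cleavage would force long acid exposure, with solvolysis of the allylic chloride or benzoyl migration between O2 and O3.
   - Fallback (sets out from 11, comes back at 13): the two events are separated and run without protic strong acid. Buffered halide opening (LiCl, AcOH, THF, rt) gives 12, which is now isolated. BCl3 (CH2Cl2, −78 °C), a chloride-only Lewis acid, then cleaves the acetal. No compound outside the list is made (F0).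

Further compounds
F1 | step 5 | (2Z)-2-[(1S,2S)-1-(benzoyloxy)-2-(methoxymethoxy)but-3-en-1-yl]penta-2,4-dien-1-yl benzoate | C=C/C=C(\[C@H](OC(=O)c1ccccc1)[C@@H](OCOC)C=C)COC(=O)c1ccccc1
F2 | step 5 | {(2S,3S)-2-[(1R,2S)-1-(benzoyloxy)-2-(methoxymethoxy)but-3-en-1-yl]-3-ethenyloxiran-2-yl}methyl benzoate | C=C[C@@H]1O[C@]1(COC(=O)c1ccccc1)[C@H](OC(=O)c1ccccc1)[C@@H](OCOC)C=C
F3 | step 3 | methyl (2E,4Z)-5-[(benzoyloxy)methyl]-6-oxohexa-2,4-dienoate | COC(=O)/C=C/C=C(\C=O)COC(=O)c1ccccc1
F4 | step 3 | methyl (2E,4Z,6S,7S)-5-[(benzoyloxy)methyl]-6-hydroxy-7-(methoxymethoxy)nona-2,4,8-trienoate | COC(=O)/C=C/C=C(\[C@H](O)[C@@H](OCOC)C=C)COC(=O)c1ccccc1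
F0 | step 8 | none | none
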